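**Plan**

- Numbering: ring C1 carries the C7 methylene, C2 Br, C3 OH, C4 OSO3H, C5 Br, C6 Br. The feature used is that the oxygen-bearing carbons C3 and C4 are neighbours in the only ring, a six-membered carbocycle, so they are an enediol at a lower oxidation level.
- Retrosynthetic cuts, in order: the S–O bonds at O7 and then O4; the C7–O7 bond (back to a C7 methyl); the three C–Br bonds together with the aromatic unsaturation; last the ring bond C3–C4, which opens the ring to diethyl 3-methyladipate.
- Forward: the ring is closed once, in step 2, by acyloin coupling of the two ester carbons, then aromatised and tribrominated in step 3.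
- C7 is then raised to the aldehyde, which makes O4 (para) more acidic than O3 (meta) so that O4 is sulfated first; reduction and sulfation of O7 finish the route.
- Stereochemistry: the target has no stereocentre. The methyl-bearing carbon of racemic 3-methyladipic acid is the only one on the way and becomes sp2 on aromatisation.

Key step: step 2

Assumption: the target is taken as drawn, the free bis(hydrogen sulfate); sulfated intermediates are carried as sodium salts and the acid form is released only in the last operation, cold, because aryl and benzyl hydrogen sulfates hydrolyse under their own acidity.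

**Route**

Step 1
Reactants: 1 3-methylhexanedioic acid (racemic), 2 ethanol
Product: 3 diethyl 3-methylhexanedioate (racemic)
Conditions: EtOH (excess), H2SO4 (cat.), toluene, reflux, Dean–Stark
Reagents that add atoms: ethanol, CCO
Why: Fischer esterification, driven to completion by azeotropic removal of water, converts both carboxyl groups and leaves the racemic methyl-bearing carbon untouched.

Step 2
Reactants: 3 diethyl 3-methylhexanedioate, 4 chlorotrimethylsilane
Product: 5 4-methyl-1,2-bis(trimethylsilyloxy)cyclohex-1-ene (racemic)
Conditions: Na (4.2 equiv, dispersion), Me3SiCl (4.5 equiv), toluene, 110 °C, N2, slow addition of 3; filter, distil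
Reagents that add atoms: chlorotrimethylsilane, C[Si](C)(C)Cl
Why: Sodium transfers one electron to each ester carbonyl, the two ketyl radical anions join to make the C3–C4 bond, two ethoxides leave to give the 1,2-dione, and two more electrons reduce this to the enediolate, which Me3SiCl silylates on both oxygens. The closest known reaction type is the acyloin condensation of adipate diesters run with chlorotrimethylsilane as trap (Rühlmann variant). The six-membered carbocycle closes by intramolecular carbonyl-carbon to carbonyl-carbon radical coupling of a 1,6-diester, formally a 6-exo-trig attack of one ketyl on the other ester carbonyl. No stereocentre is created; the methyl-bearing carbon stays racemic and is flattened on aromatisation in step 3. The step needs reductive coupling to win over Dieckmann condensation and over intermolecular coupling: Me3SiCl removes ethoxide as EtOSiMe3 and caps the enediolate, and slow addition of the diester to the refluxing sodium dispersion keeps the closure intramolecular. Because both ester carbons end as the oxygen-bearing ring carbons C3 and C4, there is no regiochemical choice to control.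

Step 3
Reactants: 5 4-methyl-1,2-bis(trimethylsilyloxy)cyclohex-1-ene, 6 bromine
Product: 8 3,4,6-tribromo-5-methylbenzene-1,2-diol, via 4-methylcyclohexane-1,2-dione 7 (not isolated)
Conditions: Br2 (1.05 equiv), CH2Cl2, −78 → 0 °C; concentrate; then Br2 (4.2 equiv), AcOH, 20 → 60 °C; aq. NaHSO3 wash
Reagents that add atoms: bromine, BrBr
Why: Bromine first oxidises the electron-rich bis(silyl) enediol ether to the 1,2-dione with loss of two Me3SiBr (the known bromine oxidation of acyloin silyl ethers), and in HBr/AcOH the dione then undergoes α-bromination, dehydrobromination and tautomerisation to the catechol, whose three free ring positions are filled by electrophilic aromatic bromination, the bisulfite wash returning any o-quinone to the catechol.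

Step 4
Reactants: 8 3,4,6-tribromo-5-methylbenzene-1,2-diol, 9 acetic anhydride
Product: 10 3,4,6-tribromo-5-methyl-1,2-phenylene diacetate
Conditions: Ac2O (2.5 equiv), pyridine, DMAP (cat.), CH2Cl2, 25 °C
Reagents that add atoms: acetic anhydride, CC(=O)OC(C)=O
Why: DMAP-catalysed O-acetylation caps both hindered phenols so that the catechol is not oxidised to the o-quinone by NBS in the next step.

Step 5
Reactants: 10 3,4,6-tribromo-5-methyl-1,2-phenylene diacetate, 11 N-bromosuccinimide
Product: 12 3,4,6-tribromo-5-(dibromomethyl)-1,2-phenylene diacetate
Conditions: NBS (2.5 equiv), AIBN (cat.), PhCF3, 100 °C, hν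
Reagents that add atoms: N-bromosuccinimide, O=C1CCC(=O)N1Br
Why: Wohl–Ziegler radical bromination can only attack the C7 methyl group, since the ring carries no hydrogen and the acetates are inert, and excess NBS with irradiation should push the hindered benzyl bromide on to the benzal bromide.

Step 6
Reactants: 12 3,4,6-tribromo-5-(dibromomethyl)-1,2-phenylene diacetate, 13 water
Product: 14 2,3,6-tribromo-4,5-dihydroxybenzaldehyde
Conditions: 1 M NaOH (7 equiv), THF–H2O, N2, 0 → 25 °C; then 2 M HCl
Reagents that add atoms: water, O
Why: Saponification of the two aryl acetates frees the O4 phenoxide para to C7, which expels bromide through a quinone methide, so that addition of water and loss of the second bromide give the aldehyde, the classical hydrolysis of a benzal halide as used to make hydroxybenzaldehydes from cresyl esters.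

Step 7
Reactants: 14 2,3,6-tribromo-4,5-dihydroxybenzaldehyde, 15 sodium hydrogencarbonate, 16 sulfur trioxide–pyridine complex
Product: 17 sodium 2,3,5-tribromo-4-formyl-6-hydroxyphenyl sulfate
Conditions: NaHCO3 (1.0 equiv), DMF, 25 °C; then SO3·pyridine (1.1 equiv), 0 → 25 °C; C18 (H2O–MeOH)
Reagents that add atoms: sodium hydrogencarbonate, [Na+].OC([O-])=O; sulfur trioxide–pyridine complex, [O-]S(=O)(=O)[n+]1ccccc1
Why: In the aldehyde the O4–H para to the formyl group (and meta to two bromines) is distinctly more acidic than the O3–H, so one equivalent of NaHCO3 should give mainly the O4 phenoxide, which is sulfated by the SO3–pyridine complex, the same monoanion logic that makes 3,4-dihydroxybenzaldehyde react at its 4-oxygen, applied to phenoxide O-sulfation with a sulfur trioxide–amine complex.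

Step 8
Reactants: 17 sodium 2,3,5-tribromo-4-formyl-6-hydroxyphenyl sulfate
Product: 18 sodium 2,3,5-tribromo-6-hydroxy-4-(hydroxymethyl)phenyl sulfate
Conditions: NaBH4 (1.5 equiv), MeOH–H2O, 0 °C; adjust to pH 6; C18
Reagents that add atoms: none
Why: NaBH4 reduction of the aromatic aldehyde to the primary alcohol, to which aryl sulfate monoester anions and aryl bromides are inert.

Step 9
Reactants: 18 sodium 2,3,5-tribromo-6-hydroxy-4-(hydroxymethyl)phenyl sulfate, 19 sulfur trioxide–triethylamine complex
Product: 21 (2,3,6-tribromo-5-hydroxy-4-sulfooxyphenyl)methyl hydrogen sulfate, via sodium triethylammonium disulfate salt 20 (not isolated)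
Conditions: SO3·NEt3 (2 equiv), DMF, 0 → 25 °C; then 1 M HCl (2.0 equiv), 0 °C, C18 (H2O → MeOH), lyophilise cold
Reagents that add atoms: sulfur trioxide–triethylamine complex, CC[N+](CC)(CC)S(=O)(=O)[O-]
Why: Without added base a sulfur trioxide–amine complex sulfates a primary alcohol much faster than a phenol, and here the only phenol left is weakly nucleophilic and flanked by bromine and the anionic sulfate, so O-sulfation should occur at O7 alone; because O4 is already sulfated and the free hydroxyl is meta to C7 no quinone methide can form, and cold acidification then releases the free acid.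

**Compound list**

1 | 3-methylhexanedioic acid (3-methyladipic acid, racemic) | CC(CCC(=O)O)CC(=O)O | starting material
2 | ethanol | CCO | starting material
3 | diethyl 3-methylhexanedioate (racemic) | CCOC(=O)CC(C)CCC(=O)OCC | intermediate
4 | chlorotrimethylsilane | C[Si](C)(C)Cl | starting material
5 | 4-methyl-1,2-bis(trimethylsilyloxy)cyclohex-1-ene (racemic) | CC1CCC(O[Si](C)(C)C)=C(O[Si](C)(C)C)C1 | intermediate
6 | bromine | BrBr | starting material
7 | 4-methylcyclohexane-1,2-dione (racemic, not isolated) | CC1CCC(=O)C(=O)C1 | intermediate
8 | 3,4,6-tribromo-5-methylbenzene-1,2-diol | Cc1c(Br)c(O)c(O)c(Br)c1Br | intermediate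
9 | acetic anhydride | CC(=O)OC(C)=O | starting material
10 | 3,4,6-tribromo-5-methyl-1,2-phenylene diacetate | CC(=O)Oc1c(Br)c(C)c(Br)c(Br)c1OC(C)=O | intermediate
11 | N-bromosuccinimide | O=C1CCC(=O)N1Br | starting material
12 | 3,4,6-tribromo-5-(dibromomethyl)-1,2-phenylene diacetate | CC(=O)Oc1c(Br)c(C(Br)Br)c(Br)c(Br)c1OC(C)=O | intermediate
13 | water | O | starting material
14 | 2,3,6-tribromo-4,5-dihydroxybenzaldehyde | O=Cc1c(Br)c(O)c(O)c(Br)c1Br | intermediate
15 | sodium hydrogencarbonate | [Na+].OC([O-])=O | starting material
16 | sulfur trioxide–pyridine complex | [O-]S(=O)(=O)[n+]1ccccc1 | starting material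
17 | sodium 2,3,5-tribromo-4-formyl-6-hydroxyphenyl sulfate | [Na+].[O-]S(=O)(=O)Oc1c(O)c(Br)c(C=O)c(Br)c1Br | intermediate
18 | sodium 2,3,5-tribromo-6-hydroxy-4-(hydroxymethyl)phenyl sulfate | [Na+].[O-]S(=O)(=O)Oc1c(O)c(Br)c(CO)c(Br)c1Br | intermediate
19 | sulfur trioxide–triethylamine complex | CC[N+](CC)(CC)S(=O)(=O)[O-] | starting material
20 | sodium triethylammonium (2,3,6-tribromo-5-hydroxy-4-sulfonatooxyphenyl)methyl sulfate (not isolated) | [Na+].CC[NH+](CC)CC.[O-]S(=O)(=O)OCc1c(Br)c(O)c(OS(=O)(=O)[O-])c(Br)c1Br | intermediate
21 | (2,3,6-tribromo-5-hydroxy-4-sulfooxyphenyl)methyl hydrogen sulfate | O=S(=O)(O)OCc1c(Br)c(O)c(OS(=O)(=O)O)c(Br)c1Br | target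

**Count**

Total steps: 9. Longest linear sequence: 9 steps (the route is fully linear from 1).

**Steps most likely to fail, with fallbacks**

Step 3. α-Bromination of the dione may outrun loss of HBr, leading to geminally brominated diones that cannot aromatise, or excess bromine may over-oxidise the ring to quinone and ring-cleavage products. The fallback sets out from 5 and comes back at 8. Compound 5 is treated with Br2 (1.0 equiv) alone in CH2Cl2 at −78 °C and the dione 7 is isolated. The dione is dehydrogenated with I2 (cat.) in DMSO at 90 °C, DMSO acting as the terminal oxidant, to give 4-methylbenzene-1,2-diol F1. This catechol is then tribrominated with Br2 (3.1 equiv) in AcOH at 25 °C to give 8.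

Step 7. The formyl group is twisted by its two ortho bromines and may separate the two phenol acidities less than hoped, so that sulfation spreads over O3 and O4 or goes twice, and the isomeric salts separate poorly. The fallback sets out from 14 and comes back at 17. Compound 14 is converted with NaH (2.1 equiv) in DMSO into its dianion, in which the oxide meta to the formyl group is the more nucleophilic. Alkylation with allyl bromide (1.0 equiv) should give 5-(allyloxy)-2,3,6-tribromo-4-hydroxybenzaldehyde F2, a neutral phenol that can be purified on silica. Its only free hydroxyl is sulfated (NaHCO3, SO3·pyridine, DMF) to sodium 2-(allyloxy)-3,5,6-tribromo-4-formylphenyl sulfate F3. The allyl group is removed with Pd(PPh3)4 (cat.) and sodium p-toluenesulfinate in THF–MeOH at 25 °C; allyl transfer from this electron-poor aryl ether should be much faster than insertion of zerovalent palladium into the hindered C–Br bonds. Adjustment to pH 5 gives 17.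

Step 9. The phenol at O3 may be sulfated in competition, or the benzylic alcohol, shielded by two ortho bromines, may react so slowly that forcing conditions erode the chemoselectivity. The fallback sets out from 18 and comes back at 21. The phenol of 18 is acetylated selectively in water (Ac2O, aq. NaHCO3, 0 °C; the phenoxide reacts, the alcohol does not) to give sodium 2-acetoxy-3,5,6-tribromo-4-(hydroxymethyl)phenyl sulfate F4. The single remaining hydroxyl is sulfated with excess SO3·pyridine in DMF and the product is converted with NaHCO3 into disodium [5-acetoxy-2,3,6-tribromo-4-(sulfonatooxy)phenyl]methyl sulfate F5. The activated aryl acetate is cleaved with dilute aq. NaOH at 0 °C, and cold acidification with HCl gives 21.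

**Further compounds**

F1 | step 3 | 4-methylbenzene-1,2-diol | Cc1ccc(O)c(O)c1
F2 | step 7 | 5-(allyloxy)-2,3,6-tribromo-4-hydroxybenzaldehyde | O=Cc1c(Br)c(OCC=C)c(O)c(Br)c1Br
F3 | step 7 | sodium 2-(allyloxy)-3,5,6-tribromo-4-formylphenyl sulfate | [Na+].[O-]S(=O)(=O)Oc1c(OCC=C)c(Br)c(C=O)c(Br)c1Br
F4 | step 9 | sodium 2-acetoxy-3,5,6-tribromo-4-(hydroxymethyl)phenyl sulfate | [Na+].[O-]S(=O)(=O)Oc1c(OC(C)=O)c(Br)c(CO)c(Br)c1Br
F5 | step 9 | disodium [5-acetoxy-2,3,6-tribromo-4-(sulfonatooxy)phenyl]methyl sulfate | [Na+].[Na+].[O-]S(=O)(=O)OCc1c(Br)c(OC(C)=O)c(OS(=O)(=O)[O-])c(Br)c1Br
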